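**Plan**

1. Retrosynthesis: the C9 acetate, the lactone C12–O6 bond and the C8 glycidate ester are cut first, then the C7–C8 bond of the ten-membered carbocycle, then C7–C11 (acrylate unit), C10–C1 (enoate) and C6–C7 (vinyl). This leaves nerol (C1–C6, C15), dimethyl (R)-malate (C8–C10, C14), methyl acrylate (C11–C13) and (R)-2-methylglycidol.
2. Enabling feature: C7 is the γ-carbon of a 2-(alkoxycarbonyl)allyl unit (C13H2=C11(C12O2R)–C7H) and is bonded to the oxygenated carbon C8, a homoallylic alcohol motif. The C7–C8 bond lies in the ten-membered ring only, not in the lactone ring, so a C8 aldehyde and a C13 allylic bromide on one open chain can close that ring and release the exocyclic C11=C13 methylene in one event.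
3. Forward order: the cis-epoxide ring is made first on the nerol chain; C7, the malate unit and the acrylate unit are attached to the open chain; the ten-membered carbocycle closes in step 16, the γ-lactone ring in step 18, and the acetate goes on last.
4. Stereochemistry: C4/C5 from Sharpless epoxidation, C6 from Felkin–Anh addition to the epoxy aldehyde, C9 from (R)-malate, the glycidate centre from (R)-2-methylglycidol, C7 and C8 from the ring closure. The uncontrolled centres and alkene isomers made on the way (C1, C10, the C7 carbinol, the allyl bromide geometry) are funnelled into single configurations by elimination and by the equilibrating allylchromium.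

Key step: step 16

Assumption: the target is read as the (4R,5S,6S,7R,8S,9R) germacranolide with a cis 4,5-epoxide, an (E) (ring-cis) C1=C10 enoate and a (2S)-2-methylglycidate; C1–C15 are germacrane locants (C6 lactone carbinol, C8 glycidate carbinol, C9 acetate carbinol, C11–C13 methylene-lactone carbons, C14 ester carbon, C15 methyl) and TBS = tert-butyldimethylsilyl.

**Route**

Step 1
Reactants: 1 dimethyl (R)-malate
Product: 2 methyl (3R)-3,4-dihydroxybutanoate
Conditions: BH3·SMe2, NaBH4 (cat.), THF, 0 °C to rt; then MeOH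
Reagents that add atoms: none
Why: The free α-hydroxyl binds borane and NaBH4-catalysed intramolecular hydride delivery (hydroxyl-directed chemoselective borane reduction of an α-hydroxy ester) should reduce only the adjacent ester, leaving the C9 stereocentre untouched.

Step 2
Reactants: 2 methyl (3R)-3,4-dihydroxybutanoate
Product: 3 methyl (3R)-3,4-bis[(tert-butyldimethylsilyl)oxy]butanoate
Conditions: TBSCl, imidazole, DMF, rt
Reagents that add atoms: tert-butyldimethylsilyl chloride CC(C)(C)[Si](C)(C)Cl
Why: Imidazole-promoted silyl ether formation on both hydroxyls blocks lactonisation and gives an enolisable ester whose β-oxygen is a poor leaving group.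

Step 3
Reactants: 4 (R)-2-methylglycidol
Product: 5 (2S)-2-methyloxirane-2-carboxylic acid
Conditions: RuCl3 hydrate (cat.), NaIO4, CCl4/MeCN/H2O, rt
Reagents that add atoms: water O
Why: RuO4 formed catalytically from RuCl3 and NaIO4 oxidises primary 2,3-epoxy alcohols to glycidic acids through the aldehyde hydrate without opening the epoxide, and the quaternary stereocentre cannot epimerise (the descriptor changes from R to S only because the priorities change).

Step 4
Reactants: 6 nerol
Product: 7 (2S,3R)-2,3-epoxynerol
Conditions: Ti(OiPr)4 (cat.), (+)-diethyl (2R,3R)-tartrate (cat.), t-BuOOH, 4 Å molecular sieves, CH2Cl2, −20 °C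
Reagents that add atoms: tert-butyl hydroperoxide CC(C)(C)OO
Why: Sharpless asymmetric epoxidation of the (Z) allylic alcohol with the (2R,3R)-tartrate titanium complex should deliver oxygen to the face that gives the cis-epoxide with C4 R and C5 S, and the isolated trisubstituted alkene is not touched.

Step 5
Reactants: 7 (2S,3R)-2,3-epoxynerol
Product: 8 (2R,3R)-3-methyl-3-(4-methylpent-3-en-1-yl)oxirane-2-carbaldehyde
Conditions: TEMPO (cat.), PhI(OAc)2, CH2Cl2, rt
Reagents that add atoms: none
Why: Oxoammonium (TEMPO) oxidation of the primary alcohol stops at the aldehyde under nearly neutral conditions, and the epoxide carbon next to the formyl group cannot epimerise.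

Step 6
Reactants: 8 (2R,3R)-3-methyl-3-(4-methylpent-3-en-1-yl)oxirane-2-carbaldehyde
Product: 9 (1S)-1-[(2S,3R)-3-methyl-3-(4-methylpent-3-en-1-yl)oxiran-2-yl]prop-2-en-1-ol (anti epoxy alcohol, 4R,5S,6S)
Conditions: CH2=CHMgBr, THF, −78 °C; then H2O
Reagents that add atoms: vinylmagnesium bromide C=C[Mg]Br
Why: Grignard addition to an α,β-epoxy aldehyde under Felkin–Anh control (epoxide C–O bond anti to the incoming nucleophile, approach past H5 and away from the cis C3 chain) should favour the anti (erythro) epoxy alcohol, which sets C6 as S.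

Step 7
Reactants: 9 (1S)-1-[(2S,3R)-3-methyl-3-(4-methylpent-3-en-1-yl)oxiran-2-yl]prop-2-en-1-ol
Product: 10 TBS ether of 9
Conditions: TBSOTf, 2,6-lutidine, CH2Cl2, −78 °C
Reagents that add atoms: tert-butyldimethylsilyl triflate CC(C)(C)[Si](C)(C)OS(=O)(=O)C(F)(F)F
Why: Silyl triflate with a hindered pyridine base silylates the hindered secondary alcohol at low temperature, and the buffered medium should spare the epoxide.

Step 8
Reactants: 10 TBS ether of 9
Product: 12 3-[(2R,3S)-3-{(1S)-1-[(tert-butyldimethylsilyl)oxy]prop-2-en-1-yl}-2-methyloxiran-2-yl]propanal (C1 aldehyde), via secondary ozonide 11 (not isolated)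
Conditions: O3 (one equivalent, Sudan Red 7B end point), CH2Cl2, −78 °C; then PPh3
Reagents that add atoms: ozone [O-][O+]=O
Why: In this ozonolysis with reductive work-up, electrophilic ozone should react far faster with the electron-rich trisubstituted alkene than with the monosubstituted vinyl group that is deactivated by the allylic silyloxy group, and the dye end point stops the reaction after one equivalent.

Step 9
Reactants: 12 C1 aldehyde; 3 methyl (3R)-3,4-bis[(tert-butyldimethylsilyl)oxy]butanoate
Product: 15 methyl (3R)-2-{1-acetoxy-3-[(2R,3S)-3-{(1S)-1-[(tert-butyldimethylsilyl)oxy]prop-2-en-1-yl}-2-methyloxiran-2-yl]propyl}-3,4-bis[(tert-butyldimethylsilyl)oxy]butanoate (isomers at C1 and C10), via lithium enolate 13 (not isolated), via lithium aldolate 14 (not isolated)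
Conditions: LiN(iPr)2, THF, −78 °C; then 12, −78 °C; then Ac2O, −78 to 0 °C
Reagents that add atoms: acetic anhydride CC(=O)OC(C)=O
Why: Lithium ester enolate aldol addition to the unhindered aldehyde at −78 °C (where β-elimination of the silyloxy group is slow) followed by O-acetylation of the aldolate in the same flask joins C10 to C1; the two new centres are left uncontrolled because both are erased in step 12.

Step 10
Reactants: 15 β-acetoxy ester
Product: 17 C7 aldehyde (15 with the vinyl group replaced by formyl; 4R,5S,6R,9R), via secondary ozonide 16 (not isolated)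
Conditions: O3, CH2Cl2, −78 °C; then PPh3
Reagents that add atoms: ozone [O-][O+]=O
Why: Ozonolysis with reductive work-up cleaves the only C=C bond present, which is why the elimination to the C10=C1 enoate is deferred until after this step.

Step 11
Reactants: 17 C7 aldehyde
Product: 18 Baylis–Hillman adduct (17 with CHO replaced by CH(OH)–C(=CH2)CO2Me; isomers at C1, C7, C10)
Conditions: methyl acrylate (excess), DABCO, MeOH, rt
Reagents that add atoms: methyl acrylate C=CC(=O)OC
Why: In the Morita–Baylis–Hillman reaction the ammonium enolate from DABCO and methyl acrylate adds to the aldehyde and installs C11–C13; the new C7 carbinol centre needs no control because it is erased in step 13.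

Step 12
Reactants: 18 Baylis–Hillman adduct
Product: 19 (E)-enoate (C10=C1 formed, C2 trans to CO2Me; 4R,5S,6S,9R; isomers at C7 only)
Conditions: DBU, CH2Cl2, rt
Reagents that add atoms: none
Why: E1cB elimination of acetate from the β-acetoxy ester should give mainly the more stable conjugated (E) trisubstituted enoate, so the C1/C10 isomer mixture converges on one alkene (a minor Z isomer would be removed by chromatography).

Step 13
Reactants: 19 (E)-enoate
Product: 20 (Z)-allylic bromide (C7=C11 with C6 cis to C13H2Br; 4R,5S,6S,9R)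
Conditions: NBS, Me2S, CH2Cl2, 0 °C to rt
Reagents that add atoms: N-bromosuccinimide O=C1CCC(=O)N1Br
Why: Corey–Kim-type activation of the allylic alcohol as an alkoxysulfonium ion and SN2′ attack of bromide at the terminal methylene should give the (Z)-2-(bromomethyl)alk-2-enoate, the usual outcome for ester-derived Baylis–Hillman adducts; the geometry need not be pure because the allylmetal of step 16 equilibrates.

Step 14
Reactants: 20 (Z)-allylic bromide
Product: 21 C8 primary alcohol (O6 and O9 still TBS ethers)
Conditions: HF·pyridine, pyridine, THF, 0 °C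
Reagents that add atoms: none
Why: Buffered HF·pyridine should cleave the unhindered primary silyl ether much faster than the two hindered secondary ones (rate-based selective desilylation) under conditions that spare trisubstituted epoxides and allylic bromides.

Step 15
Reactants: 21 C8 primary alcohol
Product: 22 C8 aldehyde (α-silyloxy aldehyde carrying the allylic bromide; 4R,5S,6S,9R)
Conditions: TEMPO (cat.), PhI(OAc)2, CH2Cl2, rt
Reagents that add atoms: none
Why: Oxoammonium oxidation gives the aldehyde under non-basic conditions, so the acidic C9–H is not epimerised and the allylic bromide is untouched; the aldehyde is used at once.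

Step 16
Reactants: 22 C8 aldehyde
Product: 24 dimethyl (1(10)E,4R,5S,6S,7R,8S,9R)-6,9-bis[(tert-butyldimethylsilyl)oxy]-4,5-epoxy-8-hydroxygermacra-1(10),11(13)-diene-12,14-dioate, via allylchromium dichloride 23 (not isolated)
Conditions: CrCl2 (excess), THF/DMF, slow addition of 22 to about 2 millimolar, rt; then H2O
Reagents that add atoms: none
Why: CrCl2 inserts into the allylic C–Br bond by two one-electron transfers to give the σ-allyl trivalent chromium species 23, whose E/Z and regioisomeric forms interconvert by 1,3-metal shifts, so any isomer mixture of 22 converges on the (Z) primary allylchromium, which adds through its γ-carbon C7 to the chromium-bound C8 aldehyde in a closed six-membered chair transition state (Nozaki–Hiyama–Kishi carbonyl allylation, SE2′). The closest known reactions are the intramolecular CrCl2-mediated 2-(alkoxycarbonyl)allylations used to close ten-membered germacranolide rings and the syn-selective chromium-, zinc- or indium-mediated additions of (Z)-2-(bromomethyl)alk-2-enoates to aldehydes. The ten-membered carbocycle closes in a 10-exo-trig mode with respect to the aldehyde, while the former C7=C11 bond moves out of the ring to become the exocyclic C11=C13 methylene. C7 is controlled by C6: allylic 1,3-strain with the C13 methylene holds H6 in the allyl plane and the aldehyde, tethered through C5, attacks the face anti to the bulky C6 silyloxy group, which is the relationship of the trans-fused lactone; C8 is controlled by the chair geometry of the (Z)-allyl unit with C9 equatorial (7,8-syn) and, in the same sense, by polar Felkin–Anh induction from the C9 silyloxy group (8,9-anti), so the three elements are matched. The step needs γ- over α-attack (inherent to allylchromium), ring closure over oligomerisation (slow addition at high dilution) and a chromium alkoxide that does not lactonise onto the C12 or C14 ester (neutral medium, room temperature, prompt aqueous work-up), while the esters, the epoxide and the silyl ethers are inert to CrCl2.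

Step 17
Reactants: 24 macrocyclic alcohol; 5 (2S)-2-methyloxirane-2-carboxylic acid
Product: 26 8-O-[(2S)-2-methyloxirane-2-carbonyl] ester of 24, via mixed anhydride 25 (not isolated)
Conditions: 5, 2,4,6-trichlorobenzoyl chloride, Et3N, toluene, rt; then 24, DMAP, rt
Reagents that add atoms: none
Why: In the Yamaguchi esterification DMAP opens the mixed anhydride at the glycidoyl carbonyl and the acylpyridinium acylates the hindered C8 hydroxyl with retention at C8 and no risk to the quaternary glycidate centre.

Step 18
Reactants: 26 glycidate ester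
Product: 28 methyl (1(10)E,4R,5S,6S,7R,8S,9R)-4,5-epoxy-9-hydroxy-8-{[(2S)-2-methyloxirane-2-carbonyl]oxy}germacra-1(10),11(13)-dien-12,6-olid-14-oate, via seco hydroxy ester 27 (not isolated)
Conditions: HF·pyridine, pyridine, THF, 0 °C to rt
Reagents that add atoms: none
Why: Fluoride cleavage of both secondary silyl ethers frees O6 and O9, and the C6 hydroxyl, held next to the C12 acrylate ester, should close the trans-fused five-membered lactone by acid-catalysed transesterification (5-exo-trig, loss of methanol) under conditions known to spare trisubstituted epoxides and the electron-poor glycidate epoxide.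

Step 19
Reactants: 28 9-hydroxy lactone
Product: 29 methyl (1(10)E,4R,5S,6S,7R,8S,9R)-9-acetoxy-4,5-epoxy-8-{[(2S)-2-methyloxirane-2-carbonyl]oxy}germacra-1(10),11(13)-dien-12,6-olid-14-oate (CNP0274195.2)
Conditions: Ac2O, pyridine, DMAP (cat.), CH2Cl2, 0 °C
Reagents that add atoms: acetic anhydride CC(=O)OC(C)=O
Why: DMAP-catalysed acetylation of the only remaining hydroxyl (C9) completes the target without touching the two epoxides or the α-methylene lactone.

**Compound list**

1 | dimethyl (R)-malate | COC(=O)C[C@@H](O)C(=O)OC | starting material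
2 | methyl (3R)-3,4-dihydroxybutanoate | COC(=O)C[C@@H](O)CO | intermediate
3 | methyl (3R)-3,4-bis[(tert-butyldimethylsilyl)oxy]butanoate | COC(=O)C[C@@H](O[Si](C)(C)C(C)(C)C)CO[Si](C)(C)C(C)(C)C | intermediate
4 | (R)-2-methylglycidol, [(2R)-2-methyloxiran-2-yl]methanol | OC[C@]1(C)CO1 | starting material
5 | (2S)-2-methyloxirane-2-carboxylic acid | OC(=O)[C@]1(C)CO1 | intermediate
6 | nerol, (2Z)-3,7-dimethylocta-2,6-dien-1-ol | CC(C)=CCC/C(C)=C\CO | starting material
7 | (2S,3R)-2,3-epoxynerol, [(2S,3R)-3-methyl-3-(4-methylpent-3-en-1-yl)oxiran-2-yl]methanol | CC(C)=CCC[C@@]1(C)O[C@H]1CO | intermediate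
8 | (2R,3R)-3-methyl-3-(4-methylpent-3-en-1-yl)oxirane-2-carbaldehyde | CC(C)=CCC[C@@]1(C)O[C@H]1C=O | intermediate
9 | (1S)-1-[(2S,3R)-3-methyl-3-(4-methylpent-3-en-1-yl)oxiran-2-yl]prop-2-en-1-ol (4R,5S,6S) | CC(C)=CCC[C@@]1(C)O[C@H]1[C@@H](O)C=C | intermediate
10 | TBS ether of 9 (4R,5S,6S) | CC(C)=CCC[C@@]1(C)O[C@H]1[C@@H](O[Si](C)(C)C(C)(C)C)C=C | intermediate
11 | secondary ozonide of 10 (3,3-dimethyl-1,2,4-trioxolane at the former C1=C(CH3)2 bond) | CC1(C)OOC(CC[C@@]2(C)O[C@H]2[C@@H](O[Si](C)(C)C(C)(C)C)C=C)O1 | intermediate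
12 | 3-[(2R,3S)-3-{(1S)-1-[(tert-butyldimethylsilyl)oxy]prop-2-en-1-yl}-2-methyloxiran-2-yl]propanal (C1 aldehyde) | O=CCC[C@@]1(C)O[C@H]1[C@@H](O[Si](C)(C)C(C)(C)C)C=C | intermediate
13 | lithium enolate of 3 | COC([O-])=C[C@@H](O[Si](C)(C)C(C)(C)C)CO[Si](C)(C)C(C)(C)C.[Li+] | intermediate
14 | lithium aldolate from 13 and 12 (isomers at C1, C10) | COC(=O)C([C@@H](O[Si](C)(C)C(C)(C)C)CO[Si](C)(C)C(C)(C)C)C([O-])CC[C@@]1(C)O[C@H]1[C@@H](O[Si](C)(C)C(C)(C)C)C=C.[Li+] | intermediate
15 | methyl (3R)-2-{1-acetoxy-3-[(2R,3S)-3-{(1S)-1-[(tert-butyldimethylsilyl)oxy]prop-2-en-1-yl}-2-methyloxiran-2-yl]propyl}-3,4-bis[(tert-butyldimethylsilyl)oxy]butanoate (4R,5S,6S,9R; isomers at C1, C10) | COC(=O)C([C@@H](O[Si](C)(C)C(C)(C)C)CO[Si](C)(C)C(C)(C)C)C(OC(C)=O)CC[C@@]1(C)O[C@H]1[C@@H](O[Si](C)(C)C(C)(C)C)C=C | intermediate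
16 | secondary ozonide of 15 (1,2,4-trioxolane at the former vinyl group) | COC(=O)C([C@@H](O[Si](C)(C)C(C)(C)C)CO[Si](C)(C)C(C)(C)C)C(OC(C)=O)CC[C@@]1(C)O[C@H]1[C@@H](O[Si](C)(C)C(C)(C)C)C1OOCO1 | intermediate
17 | C7 aldehyde: 15 with formyl in place of vinyl (4R,5S,6R,9R; isomers at C1, C10) | COC(=O)C([C@@H](O[Si](C)(C)C(C)(C)C)CO[Si](C)(C)C(C)(C)C)C(OC(C)=O)CC[C@@]1(C)O[C@H]1[C@@H](O[Si](C)(C)C(C)(C)C)C=O | intermediate
18 | Baylis–Hillman adduct: C7 carbinol bearing the 1-(methoxycarbonyl)vinyl group (4R,5S,6S,9R; isomers at C1, C7, C10) | COC(=O)C([C@@H](O[Si](C)(C)C(C)(C)C)CO[Si](C)(C)C(C)(C)C)C(OC(C)=O)CC[C@@]1(C)O[C@H]1[C@@H](O[Si](C)(C)C(C)(C)C)C(O)C(=C)C(=O)OC | intermediate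
19 | (E)-enoate at C10=C1 with the C7 Baylis–Hillman carbinol (4R,5S,6S,9R; isomers at C7) | CC(C)(C)[Si](C)(C)OC[C@H](O[Si](C)(C)C(C)(C)C)/C(C(=O)OC)=C\CC[C@@]1(C)O[C@H]1[C@@H](O[Si](C)(C)C(C)(C)C)C(O)C(=C)C(=O)OC | intermediate
20 | (Z)-allylic bromide: C7=C11(CO2Me)–C13H2Br with C6 cis to C13, (E)-enoate at C10=C1, TBS ethers on O6, O8, O9 (4R,5S,6S,9R) | CC(C)(C)[Si](C)(C)OC[C@H](O[Si](C)(C)C(C)(C)C)/C(C(=O)OC)=C\CC[C@@]1(C)O[C@H]1[C@@H](O[Si](C)(C)C(C)(C)C)/C=C(\CBr)C(=O)OC | intermediate
21 | C8 primary alcohol of 20 (4R,5S,6S,9R) | OC[C@H](O[Si](C)(C)C(C)(C)C)/C(C(=O)OC)=C\CC[C@@]1(C)O[C@H]1[C@@H](O[Si](C)(C)C(C)(C)C)/C=C(\CBr)C(=O)OC | intermediate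
22 | C8 aldehyde, the cyclisation substrate (4R,5S,6S,9R) | O=C[C@H](O[Si](C)(C)C(C)(C)C)/C(C(=O)OC)=C\CC[C@@]1(C)O[C@H]1[C@@H](O[Si](C)(C)C(C)(C)C)/C=C(\CBr)C(=O)OC | intermediate
23 | σ-allyl trivalent chromium dichloride from 22 (CrCl2 on C13) | O=C[C@H](O[Si](C)(C)C(C)(C)C)/C(C(=O)OC)=C\CC[C@@]1(C)O[C@H]1[C@@H](O[Si](C)(C)C(C)(C)C)/C=C(\C[Cr](Cl)Cl)C(=O)OC | intermediate
24 | dimethyl (1(10)E,4R,5S,6S,7R,8S,9R)-6,9-bis[(tert-butyldimethylsilyl)oxy]-4,5-epoxy-8-hydroxygermacra-1(10),11(13)-diene-12,14-dioate | C=C(C(=O)OC)[C@@H]1[C@H](O)[C@H](O[Si](C)(C)C(C)(C)C)/C(C(=O)OC)=C\CC[C@@]2(C)O[C@H]2[C@H]1O[Si](C)(C)C(C)(C)C | intermediate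
25 | mixed anhydride of 5 with 2,4,6-trichlorobenzoic acid | Clc1cc(Cl)c(c(Cl)c1)C(=O)OC(=O)[C@]1(C)CO1 | intermediate
26 | 8-O-[(2S)-2-methyloxirane-2-carbonyl] ester of 24 (4R,5S,6S,7R,8S,9R) | C=C(C(=O)OC)[C@@H]1[C@H](OC(=O)[C@]2(C)CO2)[C@H](O[Si](C)(C)C(C)(C)C)/C(C(=O)OC)=C\CC[C@@]2(C)O[C@H]2[C@H]1O[Si](C)(C)C(C)(C)C | intermediate
27 | seco hydroxy ester: 26 with free C6 and C9 hydroxyls (same spatial arrangement as 26) | C=C(C(=O)OC)[C@@H]1[C@H](OC(=O)[C@]2(C)CO2)[C@H](O)/C(C(=O)OC)=C\CC[C@@]2(C)O[C@H]2[C@H]1O | intermediate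
28 | methyl (1(10)E,4R,5S,6S,7R,8S,9R)-4,5-epoxy-9-hydroxy-8-{[(2S)-2-methyloxirane-2-carbonyl]oxy}germacra-1(10),11(13)-dien-12,6-olid-14-oate | C=C1C(=O)O[C@H]2[C@H]1[C@H](OC(=O)[C@]1(C)CO1)[C@H](O)/C(C(=O)OC)=C\CC[C@@]1(C)O[C@@H]21 | intermediate
29 | methyl (1(10)E,4R,5S,6S,7R,8S,9R)-9-acetoxy-4,5-epoxy-8-{[(2S)-2-methyloxirane-2-carbonyl]oxy}germacra-1(10),11(13)-dien-12,6-olid-14-oate | C=C1C(=O)O[C@H]2[C@H]1[C@H](OC(=O)[C@]1(C)CO1)[C@H](OC(C)=O)/C(C(=O)OC)=C\CC[C@@]1(C)O[C@@H]21 | target

**Step count and risks**

Total step count: 19. Longest linear sequence: 16 steps (nerol 6 to target 29, steps 4 to 19).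

Steps most likely to fail:

Step 16. The ring closure may deliver the aldehyde to the wrong face of the allyl unit or present the wrong aldehyde face (epimers at C7 or C8), may oligomerise, or the chromium alkoxide may lactonise onto the C12 or C14 ester. The fallback replaces the equilibrating allylchromium by a configurationally fixed allylboron reagent and sets out from 20. Borylation of the allylic bromide with bis(pinacolato)diboron under Pd2(dba)3 catalysis should give the primary (Z)-allylboronate F1. Selective cleavage of the primary silyl ether with buffered HF·pyridine gives the C8 alcohol F2, and TEMPO/PhI(OAc)2 oxidation gives the aldehyde F3. Warming F3 in dilute toluene should close the ring by intramolecular allylboration through a closed chair transition state, in which the oxygen is held as a borate and cannot lactonise. Hydrolytic work-up at neutral pH comes back to the route at 24.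

Step 11. Addition to the hindered α-silyloxy aldehyde may be slow, and long exposure to the amine may enolise C6, with epimerisation or β-opening of the epoxide. The fallback uses a preformed α-acrylate anion equivalent in place of amine catalysis and sets out from 17. Hydroalumination of methyl propiolate with iBu2AlH and N-methylmorpholine N-oxide in THF at 0 °C gives [1-(methoxycarbonyl)vinyl]diisobutylaluminium F4, which should add to the aldehyde of 17 within minutes under non-basic conditions and comes back to the route at 18.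

Step 6. Facial selectivity in the Grignard addition to the epoxy aldehyde may be poor, giving both C6 epimers. The fallback sets the centre by reduction in place of addition; it sets out from 9 obtained as the epimer mixture. Dess–Martin oxidation gives the epoxy vinyl ketone 1-[(2R,3R)-3-methyl-3-(4-methylpent-3-en-1-yl)oxiran-2-yl]prop-2-en-1-one F5. Reduction with Zn(BH4)2 in Et2O at −20 °C, which chelates the epoxide and carbonyl oxygens and is known to give anti (erythro) epoxy alcohols from α,β-epoxy ketones, comes back to the route at 9 as the single anti isomer.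

**Further compounds**

F1 | step 16 | pinacol (Z)-allylboronate from 20 (Bpin on C13 in place of Br) | CC(C)(C)[Si](C)(C)OC[C@H](O[Si](C)(C)C(C)(C)C)/C(C(=O)OC)=C\CC[C@@]1(C)O[C@H]1[C@@H](O[Si](C)(C)C(C)(C)C)/C=C(\CB1OC(C)(C)C(C)(C)O1)C(=O)OC
F2 | step 16 | C8 primary alcohol of F1 | OC[C@H](O[Si](C)(C)C(C)(C)C)/C(C(=O)OC)=C\CC[C@@]1(C)O[C@H]1[C@@H](O[Si](C)(C)C(C)(C)C)/C=C(\CB1OC(C)(C)C(C)(C)O1)C(=O)OC
F3 | step 16 | C8 aldehyde of F1 | O=C[C@H](O[Si](C)(C)C(C)(C)C)/C(C(=O)OC)=C\CC[C@@]1(C)O[C@H]1[C@@H](O[Si](C)(C)C(C)(C)C)/C=C(\CB1OC(C)(C)C(C)(C)O1)C(=O)OC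
F4 | step 11 | [1-(methoxycarbonyl)vinyl]diisobutylaluminium | COC(=O)C(=C)[Al](CC(C)C)CC(C)C
F5 | step 6 | 1-[(2R,3R)-3-methyl-3-(4-methylpent-3-en-1-yl)oxiran-2-yl]prop-2-en-1-one | CC(C)=CCC[C@@]1(C)O[C@H]1C(=O)C=C
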